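**Strategy**

With each decalin numbered like a drimane (C1–C10, C11 on C9; primes for the unsaturated half), the target shows cis-fused rings A/B, H-5 syn to CH3-10. A thermal intramolecular Diels–Alder reaction of an acyclic (1E,3Z)-dienylboronate (C7=C8–C9=C10) with the unactivated C5=C6 vinyl group exploits this: it closes rings A and B, forms C6–C7 and C5–C10, and sets C5, C10 and a C7–B centre from the lone C3 silyloxy stereocentre. Allylboration of formaldehyde relays C7 to C9; the resulting alcohol supplies both halves, one after directed hydrogenation, joined at C11–C11′ by sulfone alkylation. C3 is finally inverted by oxidation and reduction.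

Key step: step 7

Remark: α/β refer to the usual terpenoid drawing with CH3-10 β; the SMILES is read as 3α-OH, 5β-H, 9α-H, 10β-CH3 in both halves (both decalins cis-fused) and 8α-CH3 (8β-H) in the saturated half.

**Route**

Step 1
Reactants: 1 [2-(1,3-dioxan-2-yl)ethyl]magnesium bromide; 2 propyne
Product: 5 2-[(3Z)-4-iodo-3-methylbut-3-en-1-yl]-1,3-dioxane, via alkylcopper reagent 3 (not isolated), via Z-alkenylcopper 4 (not isolated)
Conditions: CuBr·SMe2, Et2O/Me2S, −45 °C; propyne, −25 °C; then I2, −78 → 0 °C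
Reagents that add atoms: iodine, [I][I]
Why: Syn-carbocupration of a terminal alkyne places copper on the terminal carbon cis to the added alkyl chain, so iodinolysis with retention should give the Z-iodoalkene in which the future tether and the iodine are cis.

Step 2
Reactants: 5 2-[(3Z)-4-iodo-3-methylbut-3-en-1-yl]-1,3-dioxane
Product: 6 2-[(3Z)-3-methylhex-3-en-5-yn-1-yl]-1,3-dioxane
Conditions: ethynylmagnesium bromide, ZnBr2, THF, 0 °C; then 5, Pd(PPh3)4 (5 mol %), rt
Reagents that add atoms: ethynylmagnesium bromide, C#C[Mg]Br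
Why: Negishi coupling of the alkenyl iodide with ethynylzinc bromide under zerovalent palladium catalysis proceeds with retention of the Z geometry and gives the terminal enyne directly.

Step 3
Reactants: 6 2-[(3Z)-3-methylhex-3-en-5-yn-1-yl]-1,3-dioxane
Product: 7 (4Z)-4-methylhept-4-en-6-ynal
Conditions: 2 M HCl, THF, 40 °C
Reagents that add atoms: water, O
Why: Acid-catalysed acetal hydrolysis should free the aldehyde without isomerising the Z-enyne, which is not conjugated to the carbonyl group.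

Step 4
Reactants: 7 (4Z)-4-methylhept-4-en-6-ynal
Product: 8 (4S,7Z)-3,3,7-trimethyldeca-1,7-dien-9-yn-4-ol
Conditions: (+)-Ipc2BH [from (−)-α-pinene], 3-methylbuta-1,2-diene, THF, −25 °C; then 7, −78 °C; NaOH, H2O2
Reagents that add atoms: 3-methylbuta-1,2-diene, CC(C)=C=C
Why: Brown asymmetric reverse prenylation: the prenylborane formed by hydroboration of the allene adds at its γ-carbon through a chair-like Zimmerman–Traxler transition state, and the isopinocampheyl groups direct it to the Re face of the aldehyde, which sets the S carbinol (C3 of the later decalin), the only stereocentre introduced by a chiral reagent.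

Step 5
Reactants: 8 (4S,7Z)-3,3,7-trimethyldeca-1,7-dien-9-yn-4-ol
Product: 9 tert-butyl(dimethyl){[(4S,7Z)-3,3,7-trimethyldeca-1,7-dien-9-yn-4-yl]oxy}silane
Conditions: TBSOTf, 2,6-lutidine, CH2Cl2, 0 °C
Reagents that add atoms: tert-butyldimethylsilyl triflate, CC(C)(C)[Si](C)(C)OS(=O)(=O)C(F)(F)F
Why: Silylation with the reactive triflate protects the hindered neopentyl alcohol as the bulky ether that later steers the cycloaddition.

Step 6
Reactants: 9 tert-butyl(dimethyl){[(4S,7Z)-3,3,7-trimethyldeca-1,7-dien-9-yn-4-yl]oxy}silane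
Product: 11 2-[(1E,3Z,7S)-7-(tert-butyldimethylsilyloxy)-2,4,8,8-tetramethyldeca-1,3,9-trien-1-yl]-4,4,5,5-tetramethyl-1,3,2-dioxaborolane, via alkenylalane 10 (not isolated)
Conditions: Me3Al, Cp2ZrCl2 (20 mol %), CH2Cl2, 0 °C → rt; then i-PrOBpin, THF, 0 °C → rt
Reagents that add atoms: trimethylaluminium, C[Al](C)C; 2-isopropoxy-4,4,5,5-tetramethyl-1,3,2-dioxaborolane, CC(C)OB1OC(C)(C)C(C)(C)O1
Why: Zirconium-catalysed carboalumination (Negishi) adds CH3 and aluminium syn across the terminal alkyne with aluminium on the terminal carbon, and aluminium-to-boron transmetalation with retention should give the 1E-dienylboronate while the hindered vinyl group stays inert.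

Step 7
Reactants: 11 2-[(1E,3Z,7S)-7-(tert-butyldimethylsilyloxy)-2,4,8,8-tetramethyldeca-1,3,9-trien-1-yl]-4,4,5,5-tetramethyl-1,3,2-dioxaborolane
Product: 12 2-[3β-(tert-butyldimethylsilyloxy)-11-nor-5β-drim-8-en-7β-yl]-4,4,5,5-tetramethyl-1,3,2-dioxaborolane
Conditions: toluene (0.01 M), BHT, sealed tube, 180 °C
Reagents that add atoms: none
Why: Heating brings the s-cis (1E,3Z)-dienylboronate over the terminal vinyl group for a concerted, suprafacial thermal [4+2] cycloaddition, the C4 gem-dimethyl group favouring the folded rotamer; the closest known reaction type is the type 1 intramolecular Diels–Alder reaction of 1,7,9-decatrienes and of 1-boronodienes. Ring B closes as the new cyclohexene through the C6–C7 and C5–C10 bonds, and ring A closes in the same event as the six-membered tether ring C10–C1–C2–C3–C4–C5 (fused mode, chair-like tether). Because the tether occupies the inside (Z) position on C10, only the cis-fused transition state is geometrically attainable, so H-5 is placed syn to CH3-10. CH3-10 and the C7 boryl group are both outside substituents of the diene and therefore end up cis on ring B, which gives the 7β-boronate. The absolute sense is relayed from C3: with the OTBS group equatorial on the chair-like tether it lies on the face of CH3-10 and H-5, which fixes C5 and C10 as in the target. No regiocontrol is needed because the four-atom tether allows one orientation only, and the step has to outrun the 1,5-hydrogen shift open to a Z-diene, for which the Thorpe–Ingold effect of C4 is relied on.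

Step 8
Reactants: 12 2-[3β-(tert-butyldimethylsilyloxy)-11-nor-5β-drim-8-en-7β-yl]-4,4,5,5-tetramethyl-1,3,2-dioxaborolane
Product: 13 3β-(tert-butyldimethylsilyloxy)-5β-drim-7-en-11-ol
Conditions: (CH2O)n, toluene, 90 °C; aqueous work-up
Reagents that add atoms: formaldehyde (from paraformaldehyde), C=O
Why: Allylboration of formaldehyde through a closed six-membered transition state forms C9–C11 on the face that carried boron, which transfers the C7 configuration to C9 (9β-CH2OH, 9α-H) and moves the alkene to C7=C8.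

Step 9
Reactants: 13 3β-(tert-butyldimethylsilyloxy)-5β-drim-7-en-11-ol
Product: 14 3β-(tert-butyldimethylsilyloxy)-5β,8βH-driman-11-ol
Conditions: [Ir(cod)(PCy3)(py)]PF6 (5 mol %), H2 (1 atm), CH2Cl2, rt
Reagents that add atoms: none
Why: Hydroxyl-directed hydrogenation: the cationic iridium catalyst binds the C11 hydroxyl and should deliver H2 to the β face of C7=C8, which sets C8 with 8β-H and 8α-CH3 trans to C11.

Step 10
Reactants: 14 3β-(tert-butyldimethylsilyloxy)-5β,8βH-driman-11-ol
Product: 15 3β-(tert-butyldimethylsilyloxy)-11-iodo-5β,8βH-drimane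
Conditions: I2, PPh3, imidazole, toluene, 60 °C
Reagents that add atoms: iodine, [I][I]
Why: Appel-type iodination converts the β-branched primary alcohol into the iodide under neutral conditions that leave the silyl ether intact.

Step 11
Reactants: 13 3β-(tert-butyldimethylsilyloxy)-5β-drim-7-en-11-ol
Product: 16 3β-(tert-butyldimethylsilyloxy)-11-(phenylsulfanyl)-5β-drim-7-ene
Conditions: PhSSPh, n-Bu3P, pyridine, rt → 50 °C
Reagents that add atoms: diphenyl disulfide, c1ccc(SSc2ccccc2)cc1
Why: Disulfide–phosphine thioetherification (Mitsunobu-like) replaces the primary hydroxyl by phenylthio through an alkoxyphosphonium ion in an SN2 process that does not touch C9.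

Step 12
Reactants: 16 3β-(tert-butyldimethylsilyloxy)-11-(phenylsulfanyl)-5β-drim-7-ene
Product: 17 3β-(tert-butyldimethylsilyloxy)-11-(phenylsulfonyl)-5β-drim-7-ene
Conditions: (NH4)6Mo7O24·4H2O (10 mol %), 30% H2O2, EtOH, 0 °C → rt
Reagents that add atoms: hydrogen peroxide, OO
Why: Molybdate-catalysed peroxide oxidation takes the sulfide to the sulfone chemoselectively in the presence of the trisubstituted alkene and the silyl ether.

Step 13
Reactants: 17 3β-(tert-butyldimethylsilyloxy)-11-(phenylsulfonyl)-5β-drim-7-ene; 15 3β-(tert-butyldimethylsilyloxy)-11-iodo-5β,8βH-drimane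
Product: 19 11-[3′β-(tert-butyldimethylsilyloxy)-11′-(phenylsulfonyl)-5′β-drim-7′-en-11′-yl]-3β-(tert-butyldimethylsilyloxy)-5β,8βH-drimane, via lithiated sulfone 18 (not isolated)
Conditions: n-BuLi, THF, −78 °C; then 15, HMPA, −78 °C → rt
Reagents that add atoms: none
Why: Julia-type sulfone alkylation: the α-sulfonyl carbanion should displace the primary iodide by SN2 in the presence of HMPA and so form the C11–C11′ bond, the new sulfone-bearing centre being removed in the next step.

Step 14
Reactants: 19 11-[3′β-(tert-butyldimethylsilyloxy)-11′-(phenylsulfonyl)-5′β-drim-7′-en-11′-yl]-3β-(tert-butyldimethylsilyloxy)-5β,8βH-drimane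
Product: 20 11-[3′β-(tert-butyldimethylsilyloxy)-5′β-drim-7′-en-11′-yl]-3β-(tert-butyldimethylsilyloxy)-5β,8βH-drimane
Conditions: 6% Na(Hg), Na2HPO4, MeOH/THF, −20 °C → rt
Reagents that add atoms: none
Why: Reductive desulfonylation by electron transfer from sodium amalgam cleaves the C–S bond and leaves the isolated alkene and the silyl ethers untouched.

Step 15
Reactants: 20 11-[3′β-(tert-butyldimethylsilyloxy)-5′β-drim-7′-en-11′-yl]-3β-(tert-butyldimethylsilyloxy)-5β,8βH-drimane
Product: 21 11-(3′β-hydroxy-5′β-drim-7′-en-11′-yl)-5β,8βH-driman-3β-ol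
Conditions: TBAF, THF, 60 °C
Reagents that add atoms: none
Why: Fluoride-induced desilylation frees both hindered secondary alcohols.

Step 16
Reactants: 21 11-(3′β-hydroxy-5′β-drim-7′-en-11′-yl)-5β,8βH-driman-3β-ol
Product: 22 11-(3′-oxo-5′β-drim-7′-en-11′-yl)-5β,8βH-driman-3-one
Conditions: Dess–Martin periodinane, NaHCO3, CH2Cl2, rt
Reagents that add atoms: none
Why: Dess–Martin oxidation converts both secondary alcohols into the 3- and 3′-ketones and thereby erases the two relay stereocentres, which have the wrong configuration for the target.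

Step 17
Reactants: 22 11-(3′-oxo-5′β-drim-7′-en-11′-yl)-5β,8βH-driman-3-one
Product: 23 11-(3′α-hydroxy-5′β-drim-7′-en-11′-yl)-5β,8βH-driman-3α-ol (CNP0194061.2)
Conditions: NaBH4, MeOH/THF, −20 °C
Reagents that add atoms: none
Why: Substrate-controlled hydride reduction: in each cis-fused A/B unit borohydride should attack C3 from the convex β face (syn to H-5 and CH3-10), the α face being shielded by the axial 4α-methyl group or by C6 depending on the ring conformer, which sets the 3α- and 3′α-carbinols of the target.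

**Compound list**

1 | [2-(1,3-dioxan-2-yl)ethyl]magnesium bromide (commercial THF solution) | Br[Mg]CCC1OCCCO1 | starting material
2 | propyne | CC#C | starting material
3 | [2-(1,3-dioxan-2-yl)ethyl]copper (MgBr2/SMe2 complex) | [Cu]CCC1OCCCO1 | intermediate
4 | [(1Z)-4-(1,3-dioxan-2-yl)-2-methylbut-1-en-1-yl]copper | [Cu]/C=C(C)\CCC1OCCCO1 | intermediate
5 | 2-[(3Z)-4-iodo-3-methylbut-3-en-1-yl]-1,3-dioxane | I/C=C(C)\CCC1OCCCO1 | intermediate
6 | 2-[(3Z)-3-methylhex-3-en-5-yn-1-yl]-1,3-dioxane | C#C/C=C(C)\CCC1OCCCO1 | intermediate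
7 | (4Z)-4-methylhept-4-en-6-ynal | C#C/C=C(C)\CCC=O | intermediate
8 | (4S,7Z)-3,3,7-trimethyldeca-1,7-dien-9-yn-4-ol | C#C/C=C(C)\CC[C@H](O)C(C)(C)C=C | intermediate
9 | tert-butyl(dimethyl){[(4S,7Z)-3,3,7-trimethyldeca-1,7-dien-9-yn-4-yl]oxy}silane | C#C/C=C(C)\CC[C@H](O[Si](C)(C)C(C)(C)C)C(C)(C)C=C | intermediate
10 | [(1E,3Z,7S)-7-(tert-butyldimethylsilyloxy)-2,4,8,8-tetramethyldeca-1,3,9-trien-1-yl]dimethylalane | C[Al](C)/C=C(C)/C=C(C)\CC[C@H](O[Si](C)(C)C(C)(C)C)C(C)(C)C=C | intermediate
11 | 2-[(1E,3Z,7S)-7-(tert-butyldimethylsilyloxy)-2,4,8,8-tetramethyldeca-1,3,9-trien-1-yl]-4,4,5,5-tetramethyl-1,3,2-dioxaborolane | CC1(C)OB(OC1(C)C)/C=C(C)/C=C(C)\CC[C@H](O[Si](C)(C)C(C)(C)C)C(C)(C)C=C | intermediate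
12 | 2-[3β-(tert-butyldimethylsilyloxy)-11-nor-5β-drim-8-en-7β-yl]-4,4,5,5-tetramethyl-1,3,2-dioxaborolane (cis-fused; OTBS, H-5, B-7 and CH3-10 all β) | CC1=C[C@@]2(C)CC[C@H](O[Si](C)(C)C(C)(C)C)C(C)(C)[C@H]2C[C@@H]1B1OC(C)(C)C(C)(C)O1 | intermediate
13 | 3β-(tert-butyldimethylsilyloxy)-5β-drim-7-en-11-ol (9α-H) | CC1=CC[C@@H]2C(C)(C)[C@@H](O[Si](C)(C)C(C)(C)C)CC[C@]2(C)[C@H]1CO | intermediate
14 | 3β-(tert-butyldimethylsilyloxy)-5β,8βH-driman-11-ol (8α-CH3; 9α-H) | OC[C@H]1[C@H](C)CC[C@@H]2C(C)(C)[C@@H](O[Si](C)(C)C(C)(C)C)CC[C@@]21C | intermediate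
15 | 3β-(tert-butyldimethylsilyloxy)-11-iodo-5β,8βH-drimane | IC[C@H]1[C@H](C)CC[C@@H]2C(C)(C)[C@@H](O[Si](C)(C)C(C)(C)C)CC[C@@]21C | intermediate
16 | 3β-(tert-butyldimethylsilyloxy)-11-(phenylsulfanyl)-5β-drim-7-ene | CC1=CC[C@@H]2C(C)(C)[C@@H](O[Si](C)(C)C(C)(C)C)CC[C@]2(C)[C@H]1CSc1ccccc1 | intermediate
17 | 3β-(tert-butyldimethylsilyloxy)-11-(phenylsulfonyl)-5β-drim-7-ene | CC1=CC[C@@H]2C(C)(C)[C@@H](O[Si](C)(C)C(C)(C)C)CC[C@]2(C)[C@H]1CS(=O)(=O)c1ccccc1 | intermediate
18 | 11-lithio derivative of sulfone 17 | CC1=CC[C@@H]2C(C)(C)[C@@H](O[Si](C)(C)C(C)(C)C)CC[C@]2(C)[C@H]1C([Li])S(=O)(=O)c1ccccc1 | intermediate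
19 | 11-[3′β-(tert-butyldimethylsilyloxy)-11′-(phenylsulfonyl)-5′β-drim-7′-en-11′-yl]-3β-(tert-butyldimethylsilyloxy)-5β,8βH-drimane (mixture at C11′) | CC1=CC[C@@H]2C(C)(C)[C@@H](O[Si](C)(C)C(C)(C)C)CC[C@]2(C)[C@H]1C(S(=O)(=O)c1ccccc1)C[C@H]1[C@H](C)CC[C@@H]2C(C)(C)[C@@H](O[Si](C)(C)C(C)(C)C)CC[C@@]21C | intermediate
20 | 11-[3′β-(tert-butyldimethylsilyloxy)-5′β-drim-7′-en-11′-yl]-3β-(tert-butyldimethylsilyloxy)-5β,8βH-drimane | CC1=CC[C@@H]2C(C)(C)[C@@H](O[Si](C)(C)C(C)(C)C)CC[C@]2(C)[C@H]1CC[C@H]1[C@H](C)CC[C@@H]2C(C)(C)[C@@H](O[Si](C)(C)C(C)(C)C)CC[C@@]21C | intermediate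
21 | 11-(3′β-hydroxy-5′β-drim-7′-en-11′-yl)-5β,8βH-driman-3β-ol (3,3′-di-epi diol) | CC1=CC[C@@H]2C(C)(C)[C@@H](O)CC[C@]2(C)[C@H]1CC[C@H]1[C@H](C)CC[C@@H]2C(C)(C)[C@@H](O)CC[C@@]21C | intermediate
22 | 11-(3′-oxo-5′β-drim-7′-en-11′-yl)-5β,8βH-driman-3-one | CC1=CC[C@@H]2C(C)(C)C(=O)CC[C@]2(C)[C@H]1CC[C@H]1[C@H](C)CC[C@@H]2C(C)(C)C(=O)CC[C@@]21C | intermediate
23 | 11-(3′α-hydroxy-5′β-drim-7′-en-11′-yl)-5β,8βH-driman-3α-ol (CNP0194061.2) | CC1=CC[C@@H]2C(C)(C)[C@H](O)CC[C@]2(C)[C@H]1CC[C@H]1[C@H](C)CC[C@@H]2C(C)(C)[C@H](O)CC[C@@]21C | target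

**Step count and risks**

Total step count: 17. Longest linear sequence: 15 steps (1–8, then 11–12 or 9–10, then 13–17).

Steps most likely to fail:

Step 7. The unactivated vinyl group may react too slowly, so that a 1,5-hydrogen shift of the Z-diene or loss of facial control takes over at the temperature required. The fallback sets out from 7 and comes back at 13, and activates the dienophile with a removable sulfone. An oxazaborolidinone-promoted Mukaiyama aldol of 7 with 1-methoxy-2-methyl-1-(trimethylsilyloxy)propene (promoter antipode that gives the 3S aldol) would give methyl (3S,6Z)-3-hydroxy-2,2,6-trimethylnon-6-en-8-ynoate F1. TBSOTf would give its silyl ether F2, and DIBAL-H at −78 °C the aldehyde F3. A Horner–Wadsworth–Emmons reaction with diethyl (phenylsulfonyl)methylphosphonate would give the E-vinyl sulfone F4, and carboalumination–borylation as in step 6 the dienylboronate F5. Its sulfone-activated dienophile should cyclise near 110 °C to the 6-phenylsulfonyl adduct F6. Allylboration of formaldehyde would then give the 6-phenylsulfonyl alcohol F7, from which Na(Hg) removes the sulfone to reach 13.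

Step 17. Hydride delivery may show poor facial selectivity, above all in the conformationally mobile unsaturated half. The fallback sets out from 22 and comes back at 23 without a new compound: a catalyst-controlled Corey–Bakshi–Shibata reduction with (S)-2-methyl-CBS-oxazaborolidine and BH3·SMe2. The catalyst binds each carbonyl anti to the quaternary C4 and should deliver hydride to the face that gives the 3R and 3′R carbinols whatever the ring conformation.

Step 13. The SN2 displacement at the β-branched iodide may be outrun by E2 elimination or by proton transfer. The fallback sets out from 13 and 14 and comes back at 20, replacing the alkylation by an olefination. Dess–Martin oxidation of 14 would give the 11-aldehyde F8. Mitsunobu thioetherification of 13 with 1-phenyl-1H-tetrazole-5-thiol would give the tetrazolyl sulfide F9, and molybdate/H2O2 oxidation the tetrazolyl sulfone F10. Julia–Kocienski olefination of F10 with F8 (KHMDS, DME, −60 °C) would give the C11=C11′ alkene F11. Diimide (from 2-nitrobenzenesulfonylhydrazide and Et3N) should then reduce the disubstituted alkene selectively and give 20.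

Further compounds
F1 | step 7 | methyl (3S,6Z)-3-hydroxy-2,2,6-trimethylnon-6-en-8-ynoate | C#C/C=C(C)\CC[C@H](O)C(C)(C)C(=O)OC
F2 | step 7 | methyl (3S,6Z)-3-(tert-butyldimethylsilyloxy)-2,2,6-trimethylnon-6-en-8-ynoate | C#C/C=C(C)\CC[C@H](O[Si](C)(C)C(C)(C)C)C(C)(C)C(=O)OC
F3 | step 7 | (3S,6Z)-3-(tert-butyldimethylsilyloxy)-2,2,6-trimethylnon-6-en-8-ynal | C#C/C=C(C)\CC[C@H](O[Si](C)(C)C(C)(C)C)C(C)(C)C=O
F4 | step 7 | E-vinyl sulfone: tert-butyl(dimethyl){[(1E,4S,7Z)-3,3,7-trimethyl-1-(phenylsulfonyl)deca-1,7-dien-9-yn-4-yl]oxy}silane | C#C/C=C(C)\CC[C@H](O[Si](C)(C)C(C)(C)C)C(C)(C)/C=C/S(=O)(=O)c1ccccc1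
F5 | step 7 | dienylboronate carrying the E-vinyl sulfone (10-phenylsulfonyl analogue of 11) | CC1(C)OB(OC1(C)C)/C=C(C)/C=C(C)\CC[C@H](O[Si](C)(C)C(C)(C)C)C(C)(C)/C=C/S(=O)(=O)c1ccccc1
F6 | step 7 | 6-phenylsulfonyl analogue of 12 | CC1=C[C@@]2(C)CC[C@H](O[Si](C)(C)C(C)(C)C)C(C)(C)[C@H]2C(S(=O)(=O)c2ccccc2)[C@@H]1B1OC(C)(C)C(C)(C)O1
F7 | step 7 | 6-phenylsulfonyl analogue of 13 | CC1=CC(S(=O)(=O)c3ccccc3)[C@@H]2C(C)(C)[C@@H](O[Si](C)(C)C(C)(C)C)CC[C@]2(C)[C@H]1CO
F0 | step 17 | none | none
F8 | step 13 | 3β-(tert-butyldimethylsilyloxy)-5β,8βH-driman-11-al | O=C[C@H]1[C@H](C)CC[C@@H]2C(C)(C)[C@@H](O[Si](C)(C)C(C)(C)C)CC[C@@]21C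
F9 | step 13 | 3β-(tert-butyldimethylsilyloxy)-11-[(1-phenyl-1H-tetrazol-5-yl)sulfanyl]-5β-drim-7-ene | CC1=CC[C@@H]2C(C)(C)[C@@H](O[Si](C)(C)C(C)(C)C)CC[C@]2(C)[C@H]1CSc1nnnn1-c1ccccc1
F10 | step 13 | 3β-(tert-butyldimethylsilyloxy)-11-[(1-phenyl-1H-tetrazol-5-yl)sulfonyl]-5β-drim-7-ene | CC1=CC[C@@H]2C(C)(C)[C@@H](O[Si](C)(C)C(C)(C)C)CC[C@]2(C)[C@H]1CS(=O)(=O)c1nnnn1-c1ccccc1
F11 | step 13 | 11,11′-didehydro analogue of 20 (E/Z mixture at C11=C11′) | CC1=CC[C@@H]2C(C)(C)[C@@H](O[Si](C)(C)C(C)(C)C)CC[C@]2(C)[C@H]1C=C[C@H]1[C@H](C)CC[C@@H]2C(C)(C)[C@@H](O[Si](C)(C)C(C)(C)C)CC[C@@]21C
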